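- The vessel is closed, stirred and held at one temperature, so you can follow each flask as the fraction of its own charge of starting material that has become target.

common to all: enzyme 4.8 µM

| run | starting material | second substrate | remark | time |
|---|---|---|---|---|
| amber | 6.5 mM | 10 mM | run made earlier |  |
| teal | 29 mM | 10 mM | run made earlier |  |
| dusk | 20 mM | 10.0 mM |  | 10 h |
| midnight | 5.0 mM | 10.0 mM |  | 3.0 h |

| run | time / h | target / % |
|---|---|---|
| amber | 0.417 | 4 |
| amber | 0.833 | 4 |
| amber | 1.33 | 9 |
| amber | 2.50 | 17 |
| amber | 5.00 | 29 |
| teal | 0.417 | 0 |
| teal | 1.33 | 5 |
| teal | 2.50 | 12 |
| teal | 4.00 | 18 |
| teal | 5.00 | 23 |

(readings scatter by 1.5 percentage points)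

1. which one finishes higher in amount of target, in percent of the starting material charged ("neither" within 2 percentage points) (dusk / midnight / neither)
2. amount of target at the end, in percent of the starting material charged, dusk
3. amount of target at the end, in percent of the starting material charged, midnight

- the analysis behind the earlier runs scatters by 1.5 percentage points, standard deviation
- a reading or a percentage of target counts all its forms, free or not

- Take the simplest case as the zero of the scale: if each molecule of starting material had the same chance per hour whatever the charge (first order), the amber and teal curves would coincide.
- Amber's last reading gives 0.0685 /h, and this number is the fractional rate: minus the natural logarithm of the fraction of the charge left, divided by the time. Teal's last reading gives 0.0523 /h.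
- Could that gap be scatter? The two readings differ by 6 percentage points against a scatter of 1.5 points each, so I take it as real: teal turns over a smaller fraction per hour than amber.
- My reckoning interpolates on the charge, which gives dusk 0.0588 /h and so 44.4% after its 10 h. Midnight's charge lies near amber's, so amber's rate gives it 18.6%.
- But the readings stop at 5.00 h, and dusk runs on past that. Teal at 2.50 h gives 0.0511 /h, close to its later value, so I see no drift to correct for.
- A second doubt: if each target took up one second substrate, dusk, charged with half as much of it, would stop at that fraction. Teal's last reading equals 66.7% of its second substrate charge, so that reading stays short of such a limit, and my figure for dusk lies below it.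
- The forecast names dusk as higher, with dusk at 40% (32% to 47%) and midnight at 20% (16% to 24%), lower than mine for dusk. It expects that the second substrate's loss “should reduce the late rate”, and its dusk figure sits where first order through teal's last reading lands.
- The flasks give 50.6% for dusk and 17.9% for midnight, so dusk finishes higher.

    starting material + enzyme ⇌ complex A (K = 28.0 /M, k = 4.40 × 10⁵ /M/h)
    complex A → enzyme + target (k = 1300 /h)
    second substrate + enzyme ⇌ complex B (K = 150 /M, k = 1.10 × 10⁶ /M/h)
    complex B → enzyme + second product (k = 160 /h)
    2 complex A ⇌ resting dimer, settled at all times (K = 2.70 × 10⁵ /M)
    target + enzyme ⇌ isomer of the product + enzyme, rate k6*[enzyme]*[target] forward; the back reaction follows from the equilibrium constant (K = 4.20, k = 1800 /M/h)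
    second substrate + target ⇌ idle adduct, settled at all times (K = 430 /M)

- Dusk's fractional rate over its whole run is 0.0706 /h, above my 0.0588 /h and near amber's 0.0685 /h. The main reason dusk stops short of its whole charge is the way back from complex A to starting material and enzyme: without that way back, dusk reaches 98.6% rather than 50.6%. The neighbour flask, dusk with 40 mM of second substrate, reaches 21.5%, a fractional rate of 0.0242 /h, a third of dusk's, with complex B at 74.9% of the catalyst.

The runs are calculated with constants of no real substance; the scatter is artificial.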